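**Plan**
1. Retrosynthesis: the phenol O–H is traced back to O–CH3. The ring C6–CH2 bond and the ring C1–CO2H bond are then cut together, giving 3-methoxybenzyne, 10-phenyldecyllithium and CO2. Last, the far phenyl–CH2 bond of the chain is cut, giving a phenyl Grignard reagent and a C10 dibromide.
2. Enabling feature: the salicylic acid ring carries three contiguous substituents, oxygen on C2, CO2H on C1 and alkyl on C6. C1 and C6 are neighbours and map onto the triple bond of an aryne. The C2 oxygen beside that triple bond decides which end takes the carbon nucleophile and which the electrophile.
3. Forward order: the chain is made first (phenyl plus C10) and turned into the alkyllithium. It is joined to the aryne from 3-fluoroanisole (F is the leaving-group helper, O-methyl the protecting and directing helper), carboxylated in the same flask, and O-demethylated last.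
4. Both benzene rings are bought and no ring is formed. The target has no stereocentre and no stereogenic double bond, so no stereochemistry has to be set.

Key step: step 3

Assumption: the three starting materials are taken as commercial. The alkyllithium of step 2 is used as a titrated solution, and its preparation is counted as a step.

Step 1
Reactants: 1 phenylmagnesium bromide (THF solution); 2 1,10-dibromodecane
Product: 3 (10-bromodecyl)benzene
Conditions: 2 (3 equiv), Li2CuCl4 (3 mol%), THF, 0 °C, slow addition of 1, then rt; aq. NH4Cl; surplus 2 recovered by distillation
Reagents that add atoms: none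
Why: Copper-catalysed Grignard–alkyl bromide cross-coupling (Kochi-type sp2–sp3 coupling) is well established for primary bromides, and slow addition of 1 to a threefold excess of the symmetrical dibromide 2 should hold the reaction at monosubstitution.

Step 2
Reactants: 3 (10-bromodecyl)benzene
Product: 4 10-phenyldecyllithium (titrated Et2O solution, used at once)
Conditions: Li wire (about 1% Na, 2.5 equiv), Et2O, −10 to 0 °C, Ar, slow addition of 3
Reagents that add atoms: lithium metal [Li]
Why: Reductive lithiation of a primary alkyl bromide by lithium metal in ether is the classical preparation of primary alkyllithiums, low temperature and slow addition suppress Wurtz coupling, and the remote phenyl ring is inert.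

Step 3
Reactants: 5 3-fluoroanisole; 4 10-phenyldecyllithium
Product: 10 2-methoxy-6-(10-phenyldecyl)benzoic acid, via 2-fluoro-6-methoxyphenyllithium 6 (not isolated), via 3-methoxybenzyne 7 (not isolated), via 2-methoxy-6-(10-phenyldecyl)phenyllithium 8 (not isolated), via lithium 2-methoxy-6-(10-phenyldecyl)benzoate 9 (not isolated)
Conditions: 5, n-BuLi (1.0 equiv), THF, −78 °C, 1.5 h; 4 (1.3 equiv, Et2O) added at −78 °C; slow warming to −10 °C over 3 h; recool to −78 °C, dry CO2 (excess); then 1 M HCl
Reagents that add atoms: carbon dioxide O=C=O
Why: This is an aryne three-component coupling (carbolithiation of an aryne followed by carboxylation), the known way from fluoroanisoles and alkyllithiums to 6-alkyl-2-methoxybenzoic acids: the C2–H of 5, flanked by F and OMe, is lithiated at −78 °C to 6, which loses LiF on warming to give 3-methoxybenzyne 7. The primary alkyllithium 4 adds to the triple bond and forms the aryl–CH2 bond, and the aryllithium 8 created on the neighbouring carbon is trapped by CO2, so two adjacent ring substituents are set in one flask. The regioselectivity needed is attack at the aryne carbon remote from OMe: the sigma-withdrawing oxygen distorts the aryne so that the remote carbon is the more linear and electrophilic one, the negative charge develops on the carbon next to oxygen where induction and Li–O coordination stabilise it, and the remote carbon is also the less hindered. The chemoselectivity needed is capture of 7 by 4 and not by 6 or 8, which is secured by the much higher nucleophilicity of a primary alkyllithium over doubly ortho-substituted aryllithiums, by a modest excess of 4 and by slow warming that keeps 7 dilute, while full consumption of n-BuLi at −78 °C before 4 is added prevents butyl transfer. No ring is closed and no stereocentre is formed. The distant phenyl ring and its benzylic CH2 should be inert to alkyllithiums at these temperatures in the absence of a chelating amine.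

Step 4
Reactants: 10 2-methoxy-6-(10-phenyldecyl)benzoic acid
Product: 11 2-hydroxy-6-(10-phenyldecyl)benzoic acid (target)
Conditions: BBr3 (2.5 equiv), CH2Cl2, −78 °C → 0 °C; then H2O
Reagents that add atoms: none
Why: Lewis-acid aryl methyl ether cleavage, in which BBr3 binds the methoxy oxygen (helped by chelation to the neighbouring carboxyl group), bromide removes the methyl group by SN2 attack and aqueous work-up frees the phenol, while the alkyl chain, the phenyl ring and the acid are untouched.

**Compound list**
1 | phenylmagnesium bromide | Br[Mg]c1ccccc1 | starting material
2 | 1,10-dibromodecane | BrCCCCCCCCCCBr | starting material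
3 | (10-bromodecyl)benzene | BrCCCCCCCCCCc1ccccc1 | intermediate
4 | 10-phenyldecyllithium | [Li]CCCCCCCCCCc1ccccc1 | intermediate
5 | 3-fluoroanisole | COc1cccc(F)c1 | starting material
6 | 2-fluoro-6-methoxyphenyllithium | [Li]c1c(F)cccc1OC | intermediate
7 | 3-methoxybenzyne | COC1=CC=CC#C1 | intermediate
8 | 2-methoxy-6-(10-phenyldecyl)phenyllithium | [Li]c1c(OC)cccc1CCCCCCCCCCc1ccccc1 | intermediate
9 | lithium 2-methoxy-6-(10-phenyldecyl)benzoate | [Li+].[O-]C(=O)c1c(OC)cccc1CCCCCCCCCCc1ccccc1 | intermediate
10 | 2-methoxy-6-(10-phenyldecyl)benzoic acid | O=C(O)c1c(OC)cccc1CCCCCCCCCCc1ccccc1 | intermediate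
11 | 2-hydroxy-6-(10-phenyldecyl)benzoic acid | O=C(O)c1c(O)cccc1CCCCCCCCCCc1ccccc1 | target

Total step count: 4. Longest linear sequence: 4 (steps 1 to 4). Compound 5 enters at step 3 without prior manipulation.

**Steps most likely to fail**

Step 3. Several processes could erode the coupling.
- The aryne may be captured by the aryllithiums present instead of by the alkyllithium, which is self-condensation.
- The alkyllithium may decay in THF during the warming phase.
- Butyl may be transferred from unconsumed n-BuLi.
- A proton may pass from unlithiated 5 to 8 before carboxylation.
- Surplus 4 is carboxylated as well, which burdens the purification.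

The fallback replaces the aryne event by a cross-coupling. It sets out from 3 and comes back to the route at 11, so step 4 is no longer needed.
- LiCl-promoted insertion of zinc dust into 3 (THF, 50 °C) should give 10-phenyldecylzinc bromide F1.
- Purchased 5-hydroxy-2,2-dimethyl-4H-1,3-benzodioxin-4-one F2 is converted with Tf2O and pyridine (CH2Cl2, 0 °C) into 2,2-dimethyl-4-oxo-4H-1,3-benzodioxin-5-yl trifluoromethanesulfonate F3.
- Negishi coupling of F1 with F3 (PdCl2(dppf), THF, 60 °C) should give 2,2-dimethyl-5-(10-phenyldecyl)-4H-1,3-benzodioxin-4-one F4.
- KOH in THF/H2O followed by HCl opens the acetonide lactone of F4 to 11.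

Step 2. Wurtz-type homocoupling on the lithium surface, sluggish initiation, and loss of titre through ether cleavage could leave too little active reagent. The fallback replaces reductive metalation by halogen–metal exchange. It sets out from 3 and comes back at 4. A Finkelstein reaction (NaI, acetone, reflux) should give (10-iododecyl)benzene F5. Lithium–iodine exchange with t-BuLi (2.1 equiv, Et2O/pentane, −78 °C) should then deliver 4 cleanly for direct use in step 3.

Step 1. Arylation at both chain ends, homocoupling of the Grignard reagent, and a tedious separation from the surplus dibromide could make the statistical coupling impractical. The fallback uses an electrophile whose two ends already differ. It sets out from 1 and comes back at 3.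
- Compound 1 (2.3 equiv, the first equivalent being spent on the hydroxyl proton) is coupled with purchased 10-bromodecan-1-ol F6 under Li2CuCl4 catalysis (THF, 0 °C) to give 10-phenyldecan-1-ol F7.
- An Appel reaction (CBr4, PPh3, CH2Cl2, 0 °C) converts F7 into 3.

**Further compounds**
F1 | step 3 | 10-phenyldecylzinc bromide | Br[Zn]CCCCCCCCCCc1ccccc1
F2 | step 3 | 5-hydroxy-2,2-dimethyl-4H-1,3-benzodioxin-4-one (purchased) | CC1(C)OC(=O)c2c(O)cccc2O1
F3 | step 3 | 2,2-dimethyl-4-oxo-4H-1,3-benzodioxin-5-yl trifluoromethanesulfonate | CC1(C)OC(=O)c2c(OS(=O)(=O)C(F)(F)F)cccc2O1
F4 | step 3 | 2,2-dimethyl-5-(10-phenyldecyl)-4H-1,3-benzodioxin-4-one | CC1(C)OC(=O)c2c(CCCCCCCCCCc3ccccc3)cccc2O1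
F5 | step 2 | (10-iododecyl)benzene | ICCCCCCCCCCc1ccccc1
F6 | step 1 | 10-bromodecan-1-ol (purchased) | OCCCCCCCCCCBr
F7 | step 1 | 10-phenyldecan-1-ol | OCCCCCCCCCCc1ccccc1
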